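The route rests on cutting the two outer diarylmethane bonds, each joining the CH2 carbon on C5 of a ring D to the ring E carbon next to the one that carries the ring E hydroxyl. Since the oxygen-bearing carbon and the CH2-bearing carbon are adjacent in ring E, one boron atom can bridge the phenol oxygen and the oxygen of a formyl group on C5 of ring D. A single operation thus joins two phenol molecules to a dialdehyde through their ortho carbons only and closes two benzodioxaborin rings. The precursor is (2S)-pinostrobin bearing 2-acetoxy-5-formylbenzyl groups on C6 and C8 of ring A, with O5 acetylated. Ionic reduction and deacetylation then deliver the target.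

Key step: step 3

Ring labels: rings A and C form the chromanone, ring B is the 2-phenyl group, rings D are the two inner benzyl rings (C1 bonded to the CH2 on ring A, C2 oxygenated, C5 carrying the second CH2), and rings E are the two outer phenol rings.

Remark on the structure: the SMILES is taken as binding, so O7 is a methyl ether and the core is (2S)-pinostrobin. The natural (−)-material is assumed to be supplied as the single (2S) enantiomer and its enantiomeric purity is to be checked by chiral HPLC before use.

Remark on stoichiometry: steps 1 and 3 each build two identical arms, so two molecules of each arm-forming partner end up in the product. The first molecule stands on the Reactants line and the second under "Reagents that add atoms".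

Step 1
Reactants: 1 (2S)-pinostrobin [(2S)-5-hydroxy-7-methoxyflavanone]; 2 4-hydroxy-3-(hydroxymethyl)benzaldehyde
Product: 4 (2S)-6,8-bis(5-formyl-2-hydroxybenzyl)-5-hydroxy-7-methoxyflavanone, via formyl ortho-quinone methide 3 (not isolated)
Conditions: 2 (3 equiv in total, added in portions), ZnCl2 (anhydrous, 2 equiv), 1,4-dioxane, 80 °C
Reagents that add atoms: 4-hydroxy-3-(hydroxymethyl)benzaldehyde (second molecule of 2, which becomes the second benzyl arm), O=Cc1ccc(O)c(CO)c1
Why: ZnCl2 ionises the ortho-hydroxybenzylic alcohol to the ortho-quinone methide 3, which C6 and C8 of ring A (the only free carbons, each flanked by two oxygen-bearing carbons) trap in a twofold Friedel–Crafts alkylation (1 + two molecules of 2 → 4 + 2 H2O), a known reaction type for 5,7-dioxygenated flavanones and salicyl alcohols, while the formyl group keeps the reagent ring too electron-poor to oligomerise and no bond at C2 is touched.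

Step 2
Reactants: 4 (2S)-6,8-bis(5-formyl-2-hydroxybenzyl)-5-hydroxy-7-methoxyflavanone
Product: 5 (2S)-5-acetoxy-6,8-bis(2-acetoxy-5-formylbenzyl)-7-methoxyflavanone
Conditions: Ac2O (4 equiv), pyridine, DMAP (cat.), CH2Cl2, 0 °C to rt
Reagents that add atoms: acetic anhydride, CC(=O)OC(C)=O
Why: DMAP-catalysed acylation (nucleophilic acyl substitution) esterifies the two acidic ring D phenols quickly and the chelated O5 hydroxyl more slowly, at a basicity and temperature too low to open ring C, so that ring D is silenced as a nucleophile, its formyl groups stay electrophilic, and O5 can no longer chelate boron together with the C4 carbonyl.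

Step 3
Reactants: 5 (2S)-5-acetoxy-6,8-bis(2-acetoxy-5-formylbenzyl)-7-methoxyflavanone; 6 phenol; 7 phenylboronic acid
Product: 9 (2S)-5-acetoxy-6,8-bis[2-acetoxy-5-(2-phenyl-4H-1,3,2-benzodioxaborin-4-yl)benzyl]-7-methoxyflavanone as a mixture of epimers at each dioxaborin C4, via phenyl hydrogen phenylboronate 8 (not isolated)
Conditions: PhOH (6 equiv), PhB(OH)2 (3 equiv), EtCO2H (0.3 equiv), toluene, reflux, Dean–Stark trap; excess PhOH then removed under high vacuum and crude 9 carried on
Reagents that add atoms: phenol (second molecule of 6, for the second arm), Oc1ccccc1; phenylboronic acid (second molecule of 7, for the second arm), OB(O)c1ccccc1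
Why: For each formyl group one phenol and one PhB(OH)2 condense to the aryloxyboron species 8, whose boron binds the formyl oxygen, and the ring E carbon ortho to the boron-bound oxygen then attacks the activated carbonyl carbon through a six-membered array, after which rearomatisation and loss of water leave the cyclic boronate (overall 5 + 2 PhOH + 2 PhB(OH)2 → 9 + 4 H2O). The closest known reaction type is the phenylboronic acid-templated ortho-specific hydroxyalkylation of phenols with aldehydes under azeotropic, weakly acidic conditions. Each 4H-1,3,2-benzodioxaborin ring is closed by the C–C bond-forming event itself, a 6-endo-trig attack of the aromatic carbon on the boron-coordinated C=O, the two B–O bonds having been set beforehand by reversible condensation. The two new stereocentres at C4 of the dioxaborins form without control because C2 is remote, so a mixture of epimers is expected and accepted, since both carbons become CH2 in step 4. The step needs ortho over para selectivity on phenol, which the O–B–O bridge secures because the tethered carbonyl cannot reach the para carbon, and it needs phenol to be the only nucleophile, which holds because ring A is fully substituted and O5 and both ring D oxygens are acetates that neither bind boron nor activate ring D. The medium is only weakly acidic and free of base, so ring C should stay closed and C2 should keep its (S) configuration.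

Step 4
Reactants: 9 (2S)-5-acetoxy-6,8-bis[2-acetoxy-5-(2-phenyl-4H-1,3,2-benzodioxaborin-4-yl)benzyl]-7-methoxyflavanone
Product: 10 (2S)-5-acetoxy-6,8-bis[2-acetoxy-5-(2-hydroxybenzyl)benzyl]-7-methoxyflavanone
Conditions: Et3SiH (2.4 equiv), CF3CO2H (10 equiv), CH2Cl2, 0 °C; aq. NaHCO3 work-up
Reagents that add atoms: none
Why: In this ionic hydrogenation CF3CO2H ionises each doubly benzylic C–O bond to a diarylmethyl cation stabilised by the ortho oxygen of ring E, Et3SiH delivers hydride to it, and aqueous work-up hydrolyses the remaining aryl boronate to free both ring E phenols, while the much slower reduction of the C4 aryl ketone is held back by the low temperature and the small excess of silane.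

Step 5
Reactants: 10 (2S)-5-acetoxy-6,8-bis[2-acetoxy-5-(2-hydroxybenzyl)benzyl]-7-methoxyflavanone
Product: 11 (2S)-5-hydroxy-6,8-bis[2-hydroxy-5-(2-hydroxybenzyl)benzyl]-7-methoxyflavanone (target)
Conditions: HCl (1.25 M in MeOH), MeOH–CH2Cl2, rt to 40 °C
Reagents that add atoms: none
Why: Acid-catalysed transesterification with methanol cleaves the three aryl acetates as methyl acetate, and because no base is present the flavanone cannot equilibrate with its chalcone, so C2 should keep the (S) configuration.

Compound list
1 | (2S)-pinostrobin, (2S)-5-hydroxy-7-methoxyflavanone | COc1cc(O)c2c(c1)O[C@H](c1ccccc1)CC2=O | starting material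
2 | 4-hydroxy-3-(hydroxymethyl)benzaldehyde | O=Cc1ccc(O)c(CO)c1 | starting material
3 | 3-methylidene-4-oxocyclohexa-1,5-diene-1-carbaldehyde (formyl ortho-quinone methide) | O=CC1=CC(=C)C(=O)C=C1 | intermediate
4 | (2S)-6,8-bis(5-formyl-2-hydroxybenzyl)-5-hydroxy-7-methoxyflavanone | COc1c(Cc2cc(C=O)ccc2O)c(O)c2c(c1Cc1cc(C=O)ccc1O)O[C@H](c1ccccc1)CC2=O | intermediate
5 | (2S)-5-acetoxy-6,8-bis(2-acetoxy-5-formylbenzyl)-7-methoxyflavanone | COc1c(Cc2cc(C=O)ccc2OC(C)=O)c(OC(C)=O)c2c(c1Cc1cc(C=O)ccc1OC(C)=O)O[C@H](c1ccccc1)CC2=O | intermediate
6 | phenol | Oc1ccccc1 | starting material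
7 | phenylboronic acid | OB(O)c1ccccc1 | starting material
8 | phenyl hydrogen phenylboronate | OB(Oc1ccccc1)c1ccccc1 | intermediate
9 | (2S)-5-acetoxy-6,8-bis[2-acetoxy-5-(2-phenyl-4H-1,3,2-benzodioxaborin-4-yl)benzyl]-7-methoxyflavanone, both epimers at each dioxaborin C4 | COc1c(Cc2cc(C3OB(c4ccccc4)Oc4ccccc34)ccc2OC(C)=O)c(OC(C)=O)c2c(c1Cc1cc(C3OB(c4ccccc4)Oc4ccccc34)ccc1OC(C)=O)O[C@H](c1ccccc1)CC2=O | intermediate
10 | (2S)-5-acetoxy-6,8-bis[2-acetoxy-5-(2-hydroxybenzyl)benzyl]-7-methoxyflavanone | COc1c(Cc2cc(Cc3ccccc3O)ccc2OC(C)=O)c(OC(C)=O)c2c(c1Cc1cc(Cc3ccccc3O)ccc1OC(C)=O)O[C@H](c1ccccc1)CC2=O | intermediate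
11 | (2S)-5-hydroxy-6,8-bis[2-hydroxy-5-(2-hydroxybenzyl)benzyl]-7-methoxyflavanone | COc1c(Cc2cc(Cc3ccccc3O)ccc2O)c(O)c2c(c1Cc1cc(Cc3ccccc3O)ccc1O)O[C@H](c1ccccc1)CC2=O | target

Step count. Total: 5 steps. Longest linear sequence: 5 steps (1 → 4 → 5 → 9 → 10 → 11).

Steps most likely to fail

Step 3. The double condensation may stall after one arm, acetyl groups may transfer to the excess phenol and re-expose ring D or O5, or the acid may drive the newly formed benzylic carbon on to a second arylation. The ortho connectivity can then be brought in by the nucleophile instead of by a tether. Setting out from 5, rhodium-catalysed 1,2-addition of two molecules of 2-(benzyloxy)phenylboronic acid (OB(O)c1ccccc1OCc1ccccc1) to the two formyl groups is run with Rh(acac)(CO)2 and 1,1'-bis(diphenylphosphino)ferrocene in DME–H2O at 80 °C; aldehydes react under these conditions while the C4 ketone and the esters should not. This should give (2S)-5-acetoxy-6,8-bis{2-acetoxy-5-[(2-benzyloxyphenyl)(hydroxy)methyl]benzyl}-7-methoxyflavanone F1. Hydrogenolysis (H2, Pd/C, EtOAc, trace AcOH, rt) then removes both benzyl ethers and both benzhydrylic hydroxyl groups and returns to the route at 10.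

Step 1. Ionisation of the formyl-bearing benzylic alcohol may be too slow, its formyl groups may condense with ring A, or long heating with ZnCl2 may begin to open ring C and erode C2, leading to incomplete benzylation, oligomerisation or partial racemisation. The formyl groups can then be introduced after the Friedel–Crafts event. Setting out from 1, the same ZnCl2-mediated bis-benzylation with two molecules of 2-hydroxy-5-iodobenzyl alcohol (OCc1cc(I)ccc1O, a purchasable building block that ionises more readily and carries no carbonyl) should give (2S)-5-hydroxy-6,8-bis(2-hydroxy-5-iodobenzyl)-7-methoxyflavanone F2. Acetylation as in step 2 gives (2S)-5-acetoxy-6,8-bis(2-acetoxy-5-iodobenzyl)-7-methoxyflavanone F3. Palladium-catalysed reductive carbonylation of both aryl iodides under neutral conditions (Pd(PPh3)4, CO, Bu3SnH added slowly, toluene, 50 °C) rejoins the route at 5.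

Step 4. Ionic hydrogenation may also attack the C4 ketone, or the diarylmethyl cations may alkylate electron-rich rings instead of taking hydride. Boron removal and deoxygenation can then be separated and the reduction done without strong acid. Setting out from 9, transesterification with 2,2-dimethylpropane-1,3-diol (THF, rt) should free (2S)-5-acetoxy-6,8-bis{2-acetoxy-5-[hydroxy(2-hydroxyphenyl)methyl]benzyl}-7-methoxyflavanone F4. Hydrogenolysis of the two benzhydrylic C–OH bonds (H2, Pd/C, EtOAc, rt) returns to the route at 10.

Further compounds
F1 | step 3 | (2S)-5-acetoxy-6,8-bis{2-acetoxy-5-[(2-benzyloxyphenyl)(hydroxy)methyl]benzyl}-7-methoxyflavanone, both epimers at each carbinol carbon | COc1c(Cc2cc(C(O)c3ccccc3OCc3ccccc3)ccc2OC(C)=O)c(OC(C)=O)c2c(c1Cc1cc(C(O)c3ccccc3OCc3ccccc3)ccc1OC(C)=O)O[C@H](c1ccccc1)CC2=O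
F2 | step 1 | (2S)-5-hydroxy-6,8-bis(2-hydroxy-5-iodobenzyl)-7-methoxyflavanone | COc1c(Cc2cc(I)ccc2O)c(O)c2c(c1Cc1cc(I)ccc1O)O[C@H](c1ccccc1)CC2=O
F3 | step 1 | (2S)-5-acetoxy-6,8-bis(2-acetoxy-5-iodobenzyl)-7-methoxyflavanone | COc1c(Cc2cc(I)ccc2OC(C)=O)c(OC(C)=O)c2c(c1Cc1cc(I)ccc1OC(C)=O)O[C@H](c1ccccc1)CC2=O
F4 | step 4 | (2S)-5-acetoxy-6,8-bis{2-acetoxy-5-[hydroxy(2-hydroxyphenyl)methyl]benzyl}-7-methoxyflavanone, both epimers at each carbinol carbon | COc1c(Cc2cc(C(O)c3ccccc3O)ccc2OC(C)=O)c(OC(C)=O)c2c(c1Cc1cc(C(O)c3ccccc3O)ccc1OC(C)=O)O[C@H](c1ccccc1)CC2=O
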